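(Readings and results were computed for an exercise; the scatter is artificial.)

The last reading of the violet flask stands at 4.00 min, and you have to decide whether to leave it stirring up to 8.0 min. Nothing more is charged.

- violet: left-handed substrate 0.20 M; right-handed substrate 0.20 M; partner 3 equiv; protic impurity 0.010 M; precatalyst 0.2 mol%; added ligand 0.80 mM; the very flask that is asked about, followed so far
- flask: left-handed substrate 0.20 M; partner 3.00 equiv; protic impurity 0.0100 M; precatalyst 0.2 mol%; added ligand 0.80 mM; right-handed substrate 0.20 M; time 8.0 min

violet run (percent of the left-handed substrate and right-handed substrate together charged)

| time / min | right-handed substrate / % | left-handed substrate / % | left-handed product / % |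
|---|---|---|---|
| 0.333 | 51 | 48 | 4 |
| 0.667 | 46 | 41 | 11 |
| 1.50 | 33 | 22 | 31 |
| 4.00 | 12 | 0 | 51 |

(readings scatter by 2 percentage points)

- catalyst is single-handed; left-handed substrate and right-handed substrate are mirror images of each other, charged as a racemate, each of them at the stated concentration
- what was read earlier has a scatter of 2 percentage points, one standard deviation

- whether the excess of right-handed substrate over left-handed substrate among what is left of the two reaches 80% by 8.0 min (no / yes)
- the highest excess of right-handed substrate over left-handed substrate among what is left of the two up to 8.0 min

1. Start from the zero of the scale. If the single-handed catalyst took both mirror-image substrates at equal speed, their fractions left would stay equal, and the excess of right-handed substrate would stay at zero.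

2. Now read the departure from that zero at 1.50 min. The left-handed substrate stands at 0.440 of its own charge and the right-handed substrate at 0.660. The logarithm of the first fraction over the logarithm of the second gives 1.98. This is the speed ratio s, the selectivity factor. It is a reading with scatter, and the pair at 0.667 min gives 2.38.

3. Suppose both substrates meet the same catalyst and partner, each in proportion to its own amount. Then the left-handed fraction is the right-handed fraction r raised to the power s, and time drops out. Let x be r raised to the power s less one. The excess is one minus x over one plus x, so it climbs as r falls.

4. The wanted 80% needs r = 0.105. Between the last two readings the logarithm of the right-handed substrate falls at 0.405 /min, a pace read with their scatter. If that pace holds, r gets there at 6.04 min, sooner than the limit. At the same pace r is reckoned at 0.0476 for 8.0 min, which gives an estimated excess of 90.3%.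

5. So leave it stirring, and sample at 6.04 min, when, by this reckoning, twice the right-handed substrate reckoned for the end is still there.

6. The forecast says yes with a top of 97%, since the level “should come shortly after 4 min if the catalyst lives”; the top reckoned here is lower.

7. The flask gives yes, with a top of 90.8%.

    partner + catalyst + left-handed substrate → catalyst + left-handed product (k = 610 /M²/s)
    partner + catalyst + right-handed substrate → catalyst + right-handed product (k = 300 /M²/s)
    precatalyst → catalyst (k = 0.0140 /s)
    catalyst + added ligand ⇌ idle complex, settled at all times (K = 6600 /M)
    partner + protic impurity → quenched reagent (k = 0.810 /M/s)

The level is reached at 5.68 min, with right-handed substrate at 5.96% of the two substrates charged together. At 8.00 min the right-handed substrate stands at 5.3% of its own charge, and s turns that fraction into an excess of 89.4%.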